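**Retrosynthetic overview**

1. Numbering as in germacranolides: ten-membered ring C1–C10 (C3 ketone, C4 methyl, C6 lactone CH–O, C7 ring-fusion CH, C8 tiglate carbon, C10 carbinol); lactone ring O–C12(=O)–C11(=C13H2)–C7–C6.
2. Enabling feature: within the ten-membered ring, C3 is a ketone carbon bonded only to two alkene carbons, C2 of the E-alkene C1=C2 and C4 of the Z-alkene C4=C5 (a divinyl ketone). C2–C3 and C3–C4 are therefore disconnected together and C3 arrives last as carbon monoxide between an alkenylstannane (C2) and an alkenyl iodide (C4); the precursor is an open chain on the preformed lactone and lacks the ring, C3 and its oxygen.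
3. The seco compound comes from Mitsunobu inversion at C8 with tiglic acid, after an indium Barbier union (C7–C8) of a 3-(bromomethyl)butenolide (C4–C7, C11–C13, C4-methyl) with a β-silyloxy aldehyde (C8–C10, C10-methyl, C1, C2); the C6 stereocentre relays C7 and C8 in that one event.
4. The butenolide comes from ring-closing metathesis, hydroalumination–iodination (Z-C4=C5 iodide) and Sharpless kinetic resolution (C6); the aldehyde from Sharpless epoxidation (C10), hydride opening and hydrostannylation (E-C1=C2 stannane).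
5. Order of ring formation: γ-lactone first (step 5 as butenolide, converted to the α-methylene lactone in step 11); ten-membered carbocycle last (step 13).

Key step: step 13

**Route**

Step 1
Reactants: 1 acrolein; 2 prop-1-ynylmagnesium bromide
Product: 3 rac-hex-1-en-4-yn-3-ol
Conditions: THF, −78 → 0 °C; aq. NH4Cl
Reagents that add atoms: none
Why: Grignard 1,2-addition of the alkynyl reagent to the aldehyde should give the racemic vinyl propynyl carbinol that holds the future C4–C7 and the C4 methyl group.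

Step 2
Reactants: 3 rac-hex-1-en-4-yn-3-ol
Product: 4 (3S)-hex-1-en-4-yn-3-ol
Conditions: Ti(OiPr)4 (15 mol %), L-(+)-diisopropyl tartrate (20 mol %), t-BuOOH (0.6 equiv), 4 Å molecular sieves, CH2Cl2, −20 °C
Reagents that add atoms: none
Why: In this Sharpless kinetic resolution the (R)-enantiomer should be epoxidised faster at its vinyl group (erythro epoxy alcohol), so that the (S)-alcohol, whose carbinol carbon becomes C6, is recovered enantioenriched.

Step 3
Reactants: 4 (3S)-hex-1-en-4-yn-3-ol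
Product: 6 (3S,4Z)-5-iodohexa-1,4-dien-3-ol, via cyclic alkenylalanate 5 (not isolated)
Conditions: NaAlH2(OCH2CH2OMe)2, THF, 0 → 23 °C; then I2, THF, −78 → 0 °C
Reagents that add atoms: iodine, II
Why: Hydroxyl-directed trans-hydroalumination of the propargylic alcohol puts hydride on the proximal and aluminium on the distal alkyne carbon, and iodinolysis with retention should give the Z-alkenyl iodide (future C4=C5) while the vinyl group and C6 stay untouched.

Step 4
Reactants: 6 (3S,4Z)-5-iodohexa-1,4-dien-3-ol; 7 2-(bromomethyl)acrylic acid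
Product: 8 (3S,4Z)-5-iodohexa-1,4-dien-3-yl 2-(bromomethyl)prop-2-enoate
Conditions: DCC, DMAP (5 mol %), CH2Cl2, −10 → 0 °C
Reagents that add atoms: none
Why: Steglich esterification acylates the secondary bis-allylic alcohol under neutral conditions without touching C6 or the allylic bromide.

Step 5
Reactants: 8 (3S,4Z)-5-iodohexa-1,4-dien-3-yl 2-(bromomethyl)prop-2-enoate
Product: 9 (5S)-3-(bromomethyl)-5-[(Z)-2-iodoprop-1-enyl]furan-2(5H)-one
Conditions: second-generation Grubbs catalyst (5 mol %), CH2Cl2, 40 °C, 0.01 M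
Reagents that add atoms: none
Why: Ring-closing metathesis between the terminal vinyl group and the 1,1-disubstituted acrylate alkene should close the butenolide (the lactone ring) with loss of ethene, the trisubstituted iodoalkene being inert to the ruthenium carbene.

Step 6
Reactants: 10 (E)-3-methylpent-2-en-4-yn-1-ol
Product: 11 [(2S,3S)-3-ethynyl-3-methyloxiran-2-yl]methanol
Conditions: Ti(OiPr)4 (10 mol %), L-(+)-diethyl tartrate (12 mol %), t-BuOOH, 4 Å molecular sieves, CH2Cl2, −20 °C
Reagents that add atoms: tert-butyl hydroperoxide, CC(C)(C)OO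
Why: Sharpless asymmetric epoxidation of the E-trisubstituted allylic alcohol with the L-(+)-tartrate should deliver oxygen to the face that gives the (2S,3S)-epoxide, which fixes the tertiary C–O stereocentre that becomes C10.

Step 7
Reactants: 11 [(2S,3S)-3-ethynyl-3-methyloxiran-2-yl]methanol
Product: 12 (3R)-3-methylpent-4-yne-1,3-diol
Conditions: NaAlH2(OCH2CH2OMe)2, THF, −20 → 0 °C; aq. potassium sodium tartrate
Reagents that add atoms: none
Why: Alkoxide-directed hydride delivery opens the 2,3-epoxy alcohol at C2 (1,3-diol formation), so the tertiary C–O bond and its configuration are retained.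

Step 8
Reactants: 12 (3R)-3-methylpent-4-yne-1,3-diol
Product: 13 (3R)-3-methyl-3,5-bis(triethylsilyloxy)pent-1-yne
Conditions: Et3SiOTf (2.4 equiv), 2,6-lutidine, CH2Cl2, −78 → 0 °C
Reagents that add atoms: triethylsilyl trifluoromethanesulfonate, CC[Si](CC)(CC)OS(=O)(=O)C(F)(F)F
Why: The silyl triflate silylates both the primary and the hindered tertiary hydroxyl group.

Step 9
Reactants: 13 (3R)-3-methyl-3,5-bis(triethylsilyloxy)pent-1-yne
Product: 14 (1E,3R)-3-methyl-3,5-bis(triethylsilyloxy)-1-(tributylstannyl)pent-1-ene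
Conditions: Bu3SnH (1.1 equiv), PdCl2(PPh3)2 (2 mol %), THF, 0 °C
Reagents that add atoms: tributyltin hydride, CCCC[SnH](CCCC)CCCC
Why: Palladium-catalysed syn-hydrostannylation of the terminal alkyne places tin on the terminal carbon, away from the quaternary centre, and should give the E-alkenylstannane (future C1=C2).

Step 10
Reactants: 14 (1E,3R)-3-methyl-3,5-bis(triethylsilyloxy)-1-(tributylstannyl)pent-1-ene
Product: 15 (3R,4E)-3-methyl-3-(triethylsilyloxy)-5-(tributylstannyl)pent-4-enal
Conditions: (COCl)2, DMSO, CH2Cl2, −78 → −40 °C; Et3N, −78 → 0 °C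
Reagents that add atoms: none
Why: Swern oxidation converts a primary triethylsilyl ether directly into the aldehyde (future C8), while the tertiary silyl ether and the alkenylstannane are not attacked.

Step 11
Reactants: 9 (5S)-3-(bromomethyl)-5-[(Z)-2-iodoprop-1-enyl]furan-2(5H)-one; 15 (3R,4E)-3-methyl-3-(triethylsilyloxy)-5-(tributylstannyl)pent-4-enal
Product: 16 (4R,5S)-4-[(1S,3R,4E)-1-hydroxy-3-methyl-3-(triethylsilyloxy)-5-(tributylstannyl)pent-4-enyl]-5-[(Z)-2-iodoprop-1-enyl]-3-methylideneoxolan-2-one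
Conditions: In powder (1.5 equiv), THF/H2O (3:1), 23 °C
Reagents that add atoms: none
Why: In this Barbier allylation the allylindium from 9 should react at its γ-carbon (C7) anti to the C6 alkenyl group (trans-lactone, exocyclic methylene formed) through a chair Zimmerman–Traxler transition state with the aldehyde residue equatorial; because the C6 substituent is fixed trans to the CH2–In group, this gives the 8S carbinol, epimeric to the target at C8.

Step 12
Reactants: 16 (4R,5S)-4-[(1S,3R,4E)-1-hydroxy-3-methyl-3-(triethylsilyloxy)-5-(tributylstannyl)pent-4-enyl]-5-[(Z)-2-iodoprop-1-enyl]-3-methylideneoxolan-2-one; 17 tiglic acid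
Product: 18 (1R,3R,4E)-1-[(2S,3R)-2-[(Z)-2-iodoprop-1-enyl]-4-methylidene-5-oxooxolan-3-yl]-3-methyl-3-(triethylsilyloxy)-5-(tributylstannyl)pent-4-enyl (E)-2-methylbut-2-enoate
Conditions: PPh3, DIAD, toluene, 0 → 23 °C
Reagents that add atoms: none
Why: Mitsunobu esterification displaces the activated C8 oxygen by tiglate with inversion, which installs the ester and corrects C8 to the 8R configuration in one step, the tertiary alcohol being protected.

Step 13
Reactants: 18 (1R,3R,4E)-1-[(2S,3R)-2-[(Z)-2-iodoprop-1-enyl]-4-methylidene-5-oxooxolan-3-yl]-3-methyl-3-(triethylsilyloxy)-5-(tributylstannyl)pent-4-enyl (E)-2-methylbut-2-enoate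
Product: 19 10-O-triethylsilyl eupaheliangolide A
Conditions: Pd2(dba)3 (10 mol %), AsPh3 (40 mol %), CO (3 atm), NMP, 55 °C; 18 added by syringe pump to a final 1 mM
Reagents that add atoms: carbon monoxide, [C-]#[O+]
Why: Oxidative addition of zerovalent palladium into the C4–I bond (Z geometry retained), insertion of CO to the C3 acylpalladium, intramolecular tin-to-palladium transfer of the E-alkenyl group at C2 and reductive elimination form C3–C4 and C2–C3 in one operation and install the ketone. The closest known reaction type is the carbonylative Stille macrocyclisation of an alkenyl halide or triflate with a tethered alkenylstannane to a macrocyclic divinyl ketone. The ten-membered carbocycle closes in the reductive elimination from an eleven-membered acyl(alkenyl)palladacycle, that is by C(sp2)–C(sp2) bond formation between C2 and C3 after CO has been taken up at C4. No stereocentre is created: C6, C7, C8 and C10 are spectators, and the E (C1=C2) and Z (C4=C5) geometries are carried over with retention from tin and iodide. The step needs CO insertion before transmetallation (otherwise a nine-membered diene), ring closure before intermolecular coupling, and no insertion of the acylpalladium into the exocyclic C11=C13 alkene; CO pressure, AsPh3 (fast transmetallation), slow addition at high dilution and the folding of the chain by the trans-lactone, the Z-alkene and the quaternary C10 should secure this.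

Step 14
Reactants: 19 10-O-triethylsilyl eupaheliangolide A
Product: 20 eupaheliangolide A
Conditions: HF·pyridine, pyridine, THF, 0 → 23 °C
Reagents that add atoms: none
Why: Fluoride-mediated desilylation frees the tertiary C10 alcohol under buffered conditions that the dienone, the lactone and the tiglate should tolerate.

**Compound list**

1 | acrolein (prop-2-enal) | C=CC=O | starting material
2 | prop-1-ynylmagnesium bromide | CC#C[Mg]Br | starting material
3 | rac-hex-1-en-4-yn-3-ol | CC#CC(O)C=C | intermediate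
4 | (3S)-hex-1-en-4-yn-3-ol | CC#C[C@@H](O)C=C | intermediate
5 | cyclic alkenylalanate, sodium (5S)-5-ethenyl-2,2-bis(2-methoxyethoxy)-3-methyl-2,5-dihydro-1,2-oxaluminol-2-uide | C=C[C@H]1C=C(C)[Al-](OCCOC)(OCCOC)O1.[Na+] | intermediate
6 | (3S,4Z)-5-iodohexa-1,4-dien-3-ol | C=C[C@H](O)/C=C(/C)I | intermediate
7 | 2-(bromomethyl)acrylic acid | C=C(CBr)C(=O)O | starting material
8 | (3S,4Z)-5-iodohexa-1,4-dien-3-yl 2-(bromomethyl)prop-2-enoate | C=C[C@H](OC(=O)C(=C)CBr)/C=C(/C)I | intermediate
9 | (5S)-3-(bromomethyl)-5-[(Z)-2-iodoprop-1-enyl]furan-2(5H)-one | O=C1O[C@H](/C=C(/C)I)C=C1CBr | intermediate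
10 | (E)-3-methylpent-2-en-4-yn-1-ol | C#C/C(C)=C/CO | starting material
11 | [(2S,3S)-3-ethynyl-3-methyloxiran-2-yl]methanol | C#C[C@]1(C)O[C@H]1CO | intermediate
12 | (3R)-3-methylpent-4-yne-1,3-diol | C#C[C@](C)(O)CCO | intermediate
13 | (3R)-3-methyl-3,5-bis(triethylsilyloxy)pent-1-yne | C#C[C@](C)(O[Si](CC)(CC)CC)CCO[Si](CC)(CC)CC | intermediate
14 | (1E,3R)-3-methyl-3,5-bis(triethylsilyloxy)-1-(tributylstannyl)pent-1-ene | CC[Si](CC)(CC)OCC[C@@](C)(O[Si](CC)(CC)CC)/C=C/[Sn](CCCC)(CCCC)CCCC | intermediate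
15 | (3R,4E)-3-methyl-3-(triethylsilyloxy)-5-(tributylstannyl)pent-4-enal | O=CC[C@@](C)(O[Si](CC)(CC)CC)/C=C/[Sn](CCCC)(CCCC)CCCC | intermediate
16 | (4R,5S)-4-[(1S,3R,4E)-1-hydroxy-3-methyl-3-(triethylsilyloxy)-5-(tributylstannyl)pent-4-enyl]-5-[(Z)-2-iodoprop-1-enyl]-3-methylideneoxolan-2-one | C=C1C(=O)O[C@H](/C=C(/C)I)[C@H]1[C@@H](O)C[C@@](C)(O[Si](CC)(CC)CC)/C=C/[Sn](CCCC)(CCCC)CCCC | intermediate
17 | tiglic acid, (E)-2-methylbut-2-enoic acid | C/C=C(\C)C(=O)O | starting material
18 | (1R,3R,4E)-1-[(2S,3R)-2-[(Z)-2-iodoprop-1-enyl]-4-methylidene-5-oxooxolan-3-yl]-3-methyl-3-(triethylsilyloxy)-5-(tributylstannyl)pent-4-enyl (E)-2-methylbut-2-enoate | C=C1C(=O)O[C@H](/C=C(/C)I)[C@H]1[C@H](OC(=O)/C(C)=C/C)C[C@@](C)(O[Si](CC)(CC)CC)/C=C/[Sn](CCCC)(CCCC)CCCC | intermediate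
19 | 10-O-triethylsilyl eupaheliangolide A, (3aR,4R,6R,7E,10Z,11aR)-6,10-dimethyl-3-methylidene-2,9-dioxo-6-(triethylsilyloxy)-2,3,3a,4,5,6,9,11a-octahydrocyclodeca[b]furan-4-yl (E)-2-methylbut-2-enoate | C=C1C(=O)O[C@@H]2/C=C(/C)C(=O)/C=C/[C@](C)(O[Si](CC)(CC)CC)C[C@@H](OC(=O)/C(C)=C/C)[C@@H]12 | intermediate
20 | eupaheliangolide A, (3aR,4R,6R,7E,10Z,11aR)-6-hydroxy-6,10-dimethyl-3-methylidene-2,9-dioxo-2,3,3a,4,5,6,9,11a-octahydrocyclodeca[b]furan-4-yl (E)-2-methylbut-2-enoate | C=C1C(=O)O[C@@H]2/C=C(/C)C(=O)/C=C/[C@](C)(O)C[C@@H](OC(=O)/C(C)=C/C)[C@@H]12 | target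

**Step count and risks**

Total step count: 14. Longest linear sequence: 9 steps (steps 1–5, then 11–14; steps 6–10, then 11–14, is equally long).

Steps most likely to fail:

1. Step 13. What may go wrong: the C3 acylpalladium inserts into the nearby exocyclic C11=C13 alkene, or couples between molecules, faster than the ten-membered ring closes. The fallback closes the ring by Nozaki–Hiyama–Kishi coupling of the C4 iodide with a C3 aldehyde and oxidises afterwards; it sets out from 13 and comes back to the route at 20. Lithiation of 13 (n-BuLi, THF, −78 °C) and addition to paraformaldehyde would give (4R)-4-methyl-4,6-bis(triethylsilyloxy)hex-2-yn-1-ol F1. Hydroxyl-directed trans-reduction with NaAlH2(OCH2CH2OMe)2 (THF, 0 °C) would give (2E,4R)-4-methyl-4,6-bis(triethylsilyloxy)hex-2-en-1-ol F2, and TBSCl/imidazole its silyl ether (2E,4R)-1-(tert-butyldimethylsilyloxy)-4-methyl-4,6-bis(triethylsilyloxy)hex-2-ene F3. Swern oxidation of the primary triethylsilyl ether would give (3R,4E)-6-(tert-butyldimethylsilyloxy)-3-methyl-3-(triethylsilyloxy)hex-4-enal F4. Indium Barbier coupling of F4 with 9, as in step 11, would give the 8S alcohol (4R,5S)-4-[(1S,3R,4E)-6-(tert-butyldimethylsilyloxy)-1-hydroxy-3-methyl-3-(triethylsilyloxy)hex-4-enyl]-5-[(Z)-2-iodoprop-1-enyl]-3-methylideneoxolan-2-one F5, and Mitsunobu esterification with 17, as in step 12, its inverted tiglate F6. HF·pyridine would remove both silyl groups to give the diol (1R,3R,4E)-3,6-dihydroxy-1-[(2S,3R)-2-[(Z)-2-iodoprop-1-enyl]-4-methylidene-5-oxooxolan-3-yl]-3-methylhex-4-enyl (E)-2-methylbut-2-enoate F7. MnO2 would oxidise only the primary allylic alcohol to the enal F8. CrCl2 with catalytic NiCl2 (DMSO, 2 mM) would close the ring between C3 and C4 to the macrocyclic C3 carbinol F9 (both C3 epimers), and MnO2 or Dess–Martin periodinane would oxidise F9 to 20.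

2. Step 12. What may go wrong: elimination towards C7=C8 or C8=C9, or no displacement at all, at the hindered secondary carbinol flanked by the ring CH and the chain leading to quaternary C10. The fallback inverts C8 by oxidation and reagent-controlled reduction and then acylates with retention; it sets out from 16 and comes back at 18. Dess–Martin periodinane (NaHCO3, CH2Cl2) would give the C8 ketone (4S,5S)-5-[(Z)-2-iodoprop-1-enyl]-3-methylidene-4-[(3R,4E)-3-methyl-3-(triethylsilyloxy)-5-(tributylstannyl)pent-4-enoyl]oxolan-2-one F10. Reduction with (S)-2-methyl-CBS-oxazaborolidine and catecholborane (toluene, −78 °C) should give the 8R alcohol (4R,5S)-4-[(1R,3R,4E)-1-hydroxy-3-methyl-3-(triethylsilyloxy)-5-(tributylstannyl)pent-4-enyl]-5-[(Z)-2-iodoprop-1-enyl]-3-methylideneoxolan-2-one F11. Yamaguchi esterification of F11 with 17 (2,4,6-trichlorobenzoyl chloride, Et3N, DMAP) would give 18.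

3. Step 5. What may go wrong: the ruthenium carbene is consumed by the allylic bromide, or the electron-poor bromomethyl acrylate alkene fails to engage, so that dimers form instead of the butenolide. The fallback introduces the bromide only after ring closure; it sets out from 6 and comes back at 9. Steglich esterification of 6 with the known 2-[(tert-butyldimethylsilyloxy)methyl]acrylic acid would give (3S,4Z)-5-iodohexa-1,4-dien-3-yl 2-[(tert-butyldimethylsilyloxy)methyl]prop-2-enoate F12. Ring-closing metathesis (second-generation Grubbs catalyst) would give (5S)-3-[(tert-butyldimethylsilyloxy)methyl]-5-[(Z)-2-iodoprop-1-enyl]furan-2(5H)-one F13, and HF·pyridine the alcohol (5S)-3-(hydroxymethyl)-5-[(Z)-2-iodoprop-1-enyl]furan-2(5H)-one F14. Appel bromination (CBr4, PPh3, CH2Cl2, 0 °C) would convert F14 into 9.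

**Further compounds**

F1 | step 13 | (4R)-4-methyl-4,6-bis(triethylsilyloxy)hex-2-yn-1-ol | OCC#C[C@](C)(O[Si](CC)(CC)CC)CCO[Si](CC)(CC)CC
F2 | step 13 | (2E,4R)-4-methyl-4,6-bis(triethylsilyloxy)hex-2-en-1-ol | OC/C=C/[C@](C)(O[Si](CC)(CC)CC)CCO[Si](CC)(CC)CC
F3 | step 13 | (2E,4R)-1-(tert-butyldimethylsilyloxy)-4-methyl-4,6-bis(triethylsilyloxy)hex-2-ene | CC(C)(C)[Si](C)(C)OC/C=C/[C@](C)(O[Si](CC)(CC)CC)CCO[Si](CC)(CC)CC
F4 | step 13 | (3R,4E)-6-(tert-butyldimethylsilyloxy)-3-methyl-3-(triethylsilyloxy)hex-4-enal | CC(C)(C)[Si](C)(C)OC/C=C/[C@](C)(O[Si](CC)(CC)CC)CC=O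
F5 | step 13 | (4R,5S)-4-[(1S,3R,4E)-6-(tert-butyldimethylsilyloxy)-1-hydroxy-3-methyl-3-(triethylsilyloxy)hex-4-enyl]-5-[(Z)-2-iodoprop-1-enyl]-3-methylideneoxolan-2-one | C=C1C(=O)O[C@H](/C=C(/C)I)[C@H]1[C@@H](O)C[C@@](C)(O[Si](CC)(CC)CC)/C=C/CO[Si](C)(C)C(C)(C)C
F6 | step 13 | (1R,3R,4E)-6-(tert-butyldimethylsilyloxy)-1-[(2S,3R)-2-[(Z)-2-iodoprop-1-enyl]-4-methylidene-5-oxooxolan-3-yl]-3-methyl-3-(triethylsilyloxy)hex-4-enyl (E)-2-methylbut-2-enoate | C=C1C(=O)O[C@H](/C=C(/C)I)[C@H]1[C@H](OC(=O)/C(C)=C/C)C[C@@](C)(O[Si](CC)(CC)CC)/C=C/CO[Si](C)(C)C(C)(C)C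
F7 | step 13 | (1R,3R,4E)-3,6-dihydroxy-1-[(2S,3R)-2-[(Z)-2-iodoprop-1-enyl]-4-methylidene-5-oxooxolan-3-yl]-3-methylhex-4-enyl (E)-2-methylbut-2-enoate | C=C1C(=O)O[C@H](/C=C(/C)I)[C@H]1[C@H](OC(=O)/C(C)=C/C)C[C@@](C)(O)/C=C/CO
F8 | step 13 | (1R,3R,4E)-3-hydroxy-1-[(2S,3R)-2-[(Z)-2-iodoprop-1-enyl]-4-methylidene-5-oxooxolan-3-yl]-3-methyl-6-oxohex-4-enyl (E)-2-methylbut-2-enoate | C=C1C(=O)O[C@H](/C=C(/C)I)[C@H]1[C@H](OC(=O)/C(C)=C/C)C[C@@](C)(O)/C=C/C=O
F9 | step 13 | C3 carbinol of 20 (both C3 epimers), (3aR,4R,6R,7E,10Z,11aR)-6,9-dihydroxy-6,10-dimethyl-3-methylidene-2-oxo-2,3,3a,4,5,6,9,11a-octahydrocyclodeca[b]furan-4-yl (E)-2-methylbut-2-enoate | C=C1C(=O)O[C@@H]2/C=C(/C)C(O)/C=C/[C@](C)(O)C[C@@H](OC(=O)/C(C)=C/C)[C@@H]12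
F10 | step 12 | (4S,5S)-5-[(Z)-2-iodoprop-1-enyl]-3-methylidene-4-[(3R,4E)-3-methyl-3-(triethylsilyloxy)-5-(tributylstannyl)pent-4-enoyl]oxolan-2-one | C=C1C(=O)O[C@H](/C=C(/C)I)[C@H]1C(=O)C[C@@](C)(O[Si](CC)(CC)CC)/C=C/[Sn](CCCC)(CCCC)CCCC
F11 | step 12 | (4R,5S)-4-[(1R,3R,4E)-1-hydroxy-3-methyl-3-(triethylsilyloxy)-5-(tributylstannyl)pent-4-enyl]-5-[(Z)-2-iodoprop-1-enyl]-3-methylideneoxolan-2-one | C=C1C(=O)O[C@H](/C=C(/C)I)[C@H]1[C@H](O)C[C@@](C)(O[Si](CC)(CC)CC)/C=C/[Sn](CCCC)(CCCC)CCCC
F12 | step 5 | (3S,4Z)-5-iodohexa-1,4-dien-3-yl 2-[(tert-butyldimethylsilyloxy)methyl]prop-2-enoate | C=C[C@H](OC(=O)C(=C)CO[Si](C)(C)C(C)(C)C)/C=C(/C)I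
F13 | step 5 | (5S)-3-[(tert-butyldimethylsilyloxy)methyl]-5-[(Z)-2-iodoprop-1-enyl]furan-2(5H)-one | O=C1O[C@H](/C=C(/C)I)C=C1CO[Si](C)(C)C(C)(C)C
F14 | step 5 | (5S)-3-(hydroxymethyl)-5-[(Z)-2-iodoprop-1-enyl]furan-2(5H)-one | O=C1O[C@H](/C=C(/C)I)C=C1CO
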